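At 4.0 h, the time of reading, two flasks are compared that differ in their charge of transfer agent.

the same everywhere: free monomer 1.2 M; protic impurity 0.360 M; initiator 60 mM; stray impurity 53 mM; time 4.0 h
- autumn: transfer agent 0.0120 M
- dawn: transfer agent 0.0500 M

    living end + transfer agent → dead chain (k1 = 33 /M/h)
    free monomer + living end → monomer in chains + living end, rate k2*[living end]*[free monomer] (k2 = 15 /M/h)
    initiator + stray impurity → spent initiator (k3 = 240 /M/h)
    free monomer + initiator → living end + monomer in chains (k4 = 11 /M/h)
    protic impurity + free monomer → quenched substrate (k5 = 0.95 /M/h)

- the average divides the monomer in chains by the number of chains begun, living and dead together
- run time (autumn): 4.0 h

1. which of the two ends with the longer chains by the average number of monomer units in a chain (chains begun, living or dead) ("neither" if they lie within 10%) (autumn / dawn / neither)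
2. average number of monomer units in a chain (chains begun, living or dead) at the end, autumn
3. average number of monomer units in a chain (chains begun, living or dead) at the end, dawn

Free monomer joins chains at a rate proportional to [living end], so [living end] is the concentration to find: it turns propagation into a pseudo-first-order loss of free monomer with rate constant 15 /M/h times [living end]. Living ends come from initiator, which has two partners. With charged amounts, free monomer takes it at 13.2 /h and stray impurity at 12.7 /h, and these nearly match. Initiator therefore lasts about 0.0386 h, far shorter than the run, and at these starting rates about half of it goes to begin a chain. This starting share, the rate with free monomer over the sum of both rates, is 0.509. Multiplied by the charged initiator, with the share held at its starting value, it gives an estimate of the chains begun, 0.0306 M. Transfer agent does not enter this estimate, so it is the same for autumn and dawn, and the average in each is its monomer in chains divided by the chains begun.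

Each transfer agent ends one living end. In autumn the charge is smaller than the estimated chains begun, so by this estimate 0.0186 M of living ends remain once the transfer agent is used up, with a propagation rate constant for free monomer of 0.279 /h. In dawn the charge is larger, so it can end every chain begun, and at the charged transfer agent a living end has a half-life of 0.420 h, shorter than the run. This reckoning therefore names autumn, where the same half-life is 1.8 h, as the flask with more monomer in chains and the longer chains. It stops there, since protic impurity also consumes free monomer and the amount taken needs stepping through time.

The forecast also names autumn, with 22 units for autumn and 11.7 for dawn. Its count of chains differs from the one above: its competition “gives about 0.034 M chains begun in both runs”.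

The simulation gives autumn the longer chains, 21.7 units against 11.9 in dawn. At the end autumn holds 0.0229 M of living ends and 0.0116 M of dead chains, together 0.0345 M, more than the 0.0306 M estimated with the starting share. A further flask, like autumn but charged with 0.024 M of initiator, has the same starting share, which gives an estimate of 0.0122 M chains begun. Its monomer in chains, 30.0% of the free monomer charged, then makes 29.4 units per chain by this estimate, and the simulated average in that flask is 28.1.

The numbers of this flask belong to no real substance; the rest is arithmetic.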